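## Retrosynthetic overview

1. Feature: in the carbocycle C3a–C4–C5–C6–C7–C7a the quaternary C5 (OMe, allyl) is bonded to the C6 carbonyl. Both are carbonyl-derived carbons of like polarity, so C5–C6 is cut as a C6 aldehyde (acyl anion through a carbene) plus a C5 allyl ketone.
2. Target 26 ⇐ vinylogous ester 24 ⇐ methyl ether 22 (dehydrogenation C3a–C4 after C7–C7a) ⇐ α-ketol 21 (O-methylation).
3. 21 ⇐ keto-aldehyde 20 by the carbene benzoin closure of the carbocycle. C3a/C7a stay sp3 here so that the aldehyde is a plain α-alkoxy aldehyde, not a β,γ-unsaturated one that would conjugate, and so that C3a can relay configuration to C5.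
4. 20 ⇐ tetrahydrofuran ester 15 ⇐ lactol acetate 12 + silyl ketene acetal 14 ⇐ 3,4-cis allyl lactone 10 ⇐ lactone 7 ⇐ anti-crotylboration of aldehyde 1.
5. Ring order: tetrahydrofuran first (closed as lactone 7, step 3), carbocycle second (step 13), the two ring double bonds last (steps 15, 16).

Key step: step 13

Remark on the chemistry: atoms carry the numbering of the target benzofuranone throughout. C7, the C5 carbinol of 18/19 and the anomeric carbon of 12 are carried as epimer mixtures (their SMILES leave these centres open), because each is later oxidised or becomes sp2.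

## Route

Step 1
Reactants: 1 3,4,5-trimethoxybenzaldehyde; 2 (E)-crotylboronic acid pinacol ester
Product: 4 (1S,2S)-2-methyl-1-(3,4,5-trimethoxyphenyl)but-3-en-1-ol, via homoallyl pinacol borate 3 (not isolated)
Conditions: (S)-TRIP phosphoric acid (5 mol%), toluene, −30 °C; aqueous work-up
Reagents that add atoms: none
Why: Chiral-phosphoric-acid-catalysed crotylboration through a closed chair transition state, in which the (E)-boronate fixes the anti relationship and the acid antipode (the one expected to give the 1S,2S series) selects the aldehyde face, setting C2 and C3.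

Step 2
Reactants: 4 (1S,2S)-2-methyl-1-(3,4,5-trimethoxyphenyl)but-3-en-1-ol
Product: 6 (1S,2S)-2-methyl-1-(3,4,5-trimethoxyphenyl)butane-1,4-diol, via bis(9-BBN) adduct 5 (not isolated)
Conditions: 9-BBN (2.2 equiv), THF, 0 °C → rt; then NaOH, H2O2, 0 °C
Reagents that add atoms: hydrogen peroxide, OO
Why: Anti-Markovnikov hydroboration of the terminal alkene followed by oxidation of the C–B bond gives the primary alcohol without touching a stereocentre.

Step 3
Reactants: 6 (1S,2S)-2-methyl-1-(3,4,5-trimethoxyphenyl)butane-1,4-diol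
Product: 7 (4S,5S)-4-methyl-5-(3,4,5-trimethoxyphenyl)oxolan-2-one
Conditions: TEMPO (10 mol%), PhI(OAc)2 (2.5 equiv), CH2Cl2, rt
Reagents that add atoms: none
Why: Oxidative lactonisation of a 1,4-diol: the primary alcohol is oxidised to the aldehyde, which closes to the lactol and is oxidised on to the trans γ-lactone, closing ring O1–C2–C3–C3a–C7a.

Step 4
Reactants: 7 (4S,5S)-4-methyl-5-(3,4,5-trimethoxyphenyl)oxolan-2-one; 8 allyl bromide
Product: 9 (3S,4S,5S)-3-allyl-4-methyl-5-(3,4,5-trimethoxyphenyl)oxolan-2-one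
Conditions: LiHMDS, THF, −78 °C; 8, −78 → −40 °C
Reagents that add atoms: none
Why: Lithium enolate alkylation of a β-substituted γ-butyrolactone, with allyl bromide entering anti to the adjacent methyl group to give the 3,4-trans lactone.

Step 5
Reactants: 9 (3S,4S,5S)-3-allyl-4-methyl-5-(3,4,5-trimethoxyphenyl)oxolan-2-one
Product: 10 (3R,4S,5S)-3-allyl-4-methyl-5-(3,4,5-trimethoxyphenyl)oxolan-2-one
Conditions: LDA, THF, −78 °C; then 2,6-di-tert-butyl-4-methylphenol, −78 °C
Reagents that add atoms: none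
Why: Kinetic protonation of the lactone enolate anti to the methyl group inverts C3a, so that the allyl arm is cis to the methyl group (C3a–H on the aryl face), the configuration that the key step needs for the relay to C5.

Step 6
Reactants: 10 (3R,4S,5S)-3-allyl-4-methyl-5-(3,4,5-trimethoxyphenyl)oxolan-2-one
Product: 12 (3R,4S,5S)-3-allyl-4-methyl-5-(3,4,5-trimethoxyphenyl)oxolan-2-yl acetate, via aluminium hemiacetal 11 (not isolated)
Conditions: DIBAL-H (1.1 equiv), CH2Cl2, −78 °C; then pyridine, DMAP, Ac2O, −78 → 0 °C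
Reagents that add atoms: acetic anhydride, CC(=O)OC(C)=O
Why: Reductive acetylation of a lactone: the tetrahedral aluminium hemiacetal is stable at −78 °C and is acetylated in situ, so the epimerisable open hydroxy-aldehyde is never formed.

Step 7
Reactants: 13 methyl methoxyacetate
Product: 14 1,2-dimethoxy-1-(trimethylsilyloxy)ethene
Conditions: LDA, THF, −78 °C; TMSCl; distillation
Reagents that add atoms: chlorotrimethylsilane, C[Si](C)(C)Cl
Why: O-Silylation of the ester lithium enolate gives the silyl ketene acetal used as the Mukaiyama donor.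

Step 8
Reactants: 12 (3R,4S,5S)-3-allyl-4-methyl-5-(3,4,5-trimethoxyphenyl)oxolan-2-yl acetate; 14 1,2-dimethoxy-1-(trimethylsilyloxy)ethene
Product: 15 methyl 2-[(2R,3R,4S,5S)-3-allyl-4-methyl-5-(3,4,5-trimethoxyphenyl)oxolan-2-yl]-2-methoxyacetate (C7 epimers)
Conditions: TMSOTf (20 mol%), CH2Cl2, −78 °C
Reagents that add atoms: none
Why: Mukaiyama-type C-glycosylation: ionisation of the anomeric acetate gives the five-membered oxocarbenium ion, which the silyl ketene acetal should attack anti to both the methyl group and the allyl arm, setting C7a with its side chain trans to the arm.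

Step 9
Reactants: 15 methyl 2-[(2R,3R,4S,5S)-3-allyl-4-methyl-5-(3,4,5-trimethoxyphenyl)oxolan-2-yl]-2-methoxyacetate
Product: 17 methyl 2-methoxy-2-[(2R,3R,4S,5S)-4-methyl-3-(2-oxoethyl)-5-(3,4,5-trimethoxyphenyl)oxolan-2-yl]acetate, via vicinal diol 16 (not isolated)
Conditions: OsO4 (2 mol%), NaIO4 (4 equiv), 2,6-lutidine, dioxane/H2O, rt
Reagents that add atoms: osmium tetroxide, O=[Os](=O)(=O)=O; sodium periodate, [Na+].[O-]I(=O)(=O)=O
Why: Lemieux–Johnson oxidation: dihydroxylation of the only alkene and periodate cleavage of the diol give the C5 aldehyde, one carbon shorter.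

Step 10
Reactants: 17 methyl 2-methoxy-2-[(2R,3R,4S,5S)-4-methyl-3-(2-oxoethyl)-5-(3,4,5-trimethoxyphenyl)oxolan-2-yl]acetate; 8 allyl bromide
Product: 18 methyl 2-[(2R,3R,4S,5S)-3-(2-hydroxypent-4-en-1-yl)-4-methyl-5-(3,4,5-trimethoxyphenyl)oxolan-2-yl]-2-methoxyacetate (carbinol epimers)
Conditions: In powder, 8, THF/H2O (1:1), rt
Reagents that add atoms: none
Why: Indium-mediated Barbier allylation in aqueous THF adds allyl to the aldehyde only and leaves the methyl ester; the carbinol configuration is irrelevant because it is oxidised in step 12.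

Step 11
Reactants: 18 methyl 2-[(2R,3R,4S,5S)-3-(2-hydroxypent-4-en-1-yl)-4-methyl-5-(3,4,5-trimethoxyphenyl)oxolan-2-yl]-2-methoxyacetate
Product: 19 1-[(2R,3R,4S,5S)-2-(2-hydroxy-1-methoxyethyl)-4-methyl-5-(3,4,5-trimethoxyphenyl)oxolan-3-yl]pent-4-en-2-ol
Conditions: LiAlH4, THF, 0 °C
Reagents that add atoms: none
Why: Hydride reduction of the methyl ester to the primary alcohol; alkene, ethers and the oxolane are inert.

Step 12
Reactants: 19 1-[(2R,3R,4S,5S)-2-(2-hydroxy-1-methoxyethyl)-4-methyl-5-(3,4,5-trimethoxyphenyl)oxolan-3-yl]pent-4-en-2-ol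
Product: 20 2-methoxy-2-[(2R,3R,4S,5S)-4-methyl-3-(2-oxopent-4-en-1-yl)-5-(3,4,5-trimethoxyphenyl)oxolan-2-yl]acetaldehyde (C7 epimers)
Conditions: Dess–Martin periodinane (3 equiv), NaHCO3, CH2Cl2, 0 °C → rt; used crude
Reagents that add atoms: none
Why: Dess–Martin oxidation of both alcohols under buffered, non-basic conditions gives the α-methoxy aldehyde and the β,γ-unsaturated allyl ketone without double-bond migration.

Step 13
Reactants: 20 2-methoxy-2-[(2R,3R,4S,5S)-4-methyl-3-(2-oxopent-4-en-1-yl)-5-(3,4,5-trimethoxyphenyl)oxolan-2-yl]acetaldehyde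
Product: 21 (2S,3S,3aR,5R,7aR)-5-allyl-5-hydroxy-7-methoxy-3-methyl-2-(3,4,5-trimethoxyphenyl)-3,3a,4,5,7,7a-hexahydro-1-benzofuran-6(2H)-one (C7 epimers)
Conditions: aminoindanol-derived N-pentafluorophenyl triazolium tetrafluoroborate (15 mol%; (5aR,10bS) antipode first, the (5aS,10bR) salt if that pairing is mismatched), i-Pr2NEt (15 mol%), toluene, 0 °C → rt
Reagents that add atoms: none
Why: The carbene adds to the C6 aldehyde, proton transfer gives the hydroxy-enamine (Breslow intermediate), its carbon attacks the C5 ketone and loss of the carbene from the alkoxide gives the α-ketol. This is the carbene-catalysed intramolecular crossed aldehyde–ketone benzoin cyclisation, known with triazolium catalysts for aliphatic and sugar-derived α-alkoxy keto-aldehydes. The carbocycle C3a–C4–C5–C6–C7–C7a closes 6-exo-trig, trans-fused to the tetrahydrofuran. C5 is set in a chair-like transition state with both ring-fusion bonds equatorial, the ketone oxygen equatorial and hydrogen-bonded to the enaminol OH, and the allyl group axial on the face of the axial C3a–H (the aryl face), which is the 5R arrangement; the triazolium antipode is chosen to reinforce this substrate preference. The step needs acyl-anion addition to beat aldol closure, β-alkoxide elimination and conjugation of the allyl ketone, which the catalytic weak amine and the saturated, non-allylic aldehyde carbon should secure; the C7 epimers interconvert and converge.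

Step 14
Reactants: 21 (2S,3S,3aR,5R,7aR)-5-allyl-5-hydroxy-7-methoxy-3-methyl-2-(3,4,5-trimethoxyphenyl)-3,3a,4,5,7,7a-hexahydro-1-benzofuran-6(2H)-one
Product: 22 (2S,3S,3aR,5R,7aR)-5-allyl-5,7-dimethoxy-3-methyl-2-(3,4,5-trimethoxyphenyl)-3,3a,4,5,7,7a-hexahydro-1-benzofuran-6(2H)-one (C7 epimers)
Conditions: MeOTf (5 equiv), 2,6-di-tert-butyl-4-methylpyridine (6 equiv), CH2Cl2, rt → 40 °C
Reagents that add atoms: methyl trifluoromethanesulfonate, COS(=O)(=O)C(F)(F)F
Why: O-Alkylation of the hindered tertiary α-ketol hydroxyl with methyl triflate and a non-nucleophilic pyridine base avoids enolate formation at C7 and base-induced α-ketol rearrangement.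

Step 15
Reactants: 22 (2S,3S,3aR,5R,7aR)-5-allyl-5,7-dimethoxy-3-methyl-2-(3,4,5-trimethoxyphenyl)-3,3a,4,5,7,7a-hexahydro-1-benzofuran-6(2H)-one
Product: 24 (2S,3S,3aR,5R)-5-allyl-5,7-dimethoxy-3-methyl-2-(3,4,5-trimethoxyphenyl)-3,3a,4,5-tetrahydro-1-benzofuran-6(2H)-one, via trimethylsilyl enol ether 23 (not isolated)
Conditions: LiHMDS, TMSCl, THF, −78 °C; then Pd(OAc)2 (1.1 equiv), MeCN, rt
Reagents that add atoms: none
Why: Saegusa–Ito oxidation: C7 is the only enolisable position of the C6 ketone and C7a–H the only β-hydrogen of the palladium enolate, so the C7=C7a vinylogous ester must result and the C7 epimers converge.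

Step 16
Reactants: 24 (2S,3S,3aR,5R)-5-allyl-5,7-dimethoxy-3-methyl-2-(3,4,5-trimethoxyphenyl)-3,3a,4,5-tetrahydro-1-benzofuran-6(2H)-one
Product: 26 (2S,3S,5R)-5-allyl-5,7-dimethoxy-3-methyl-2-(3,4,5-trimethoxyphenyl)-3,5-dihydro-1-benzofuran-6(2H)-one, via trimethylsilyl dienol ether 25 (not isolated)
Conditions: LDA, TMSCl, THF, −78 °C; then DDQ (1.05 equiv), 2,6-lutidine, CH2Cl2, −40 → 0 °C
Reagents that add atoms: none
Why: γ-Deprotonation at C3a (C5 is quaternary) gives the 6-silyloxy-cyclohexa-1,3-diene, and quinone dehydrogenation of this silyl dienol ether should take hydride from the axial C4–H, which is aligned with the diene and less shielded than the C3 methine lying between the methyl and the cis aryl group, giving the linear dienone with C2, C3 and C5 untouched.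

## Compound list

1 | 3,4,5-trimethoxybenzaldehyde | COc1cc(C=O)cc(OC)c1OC | starting material
2 | (E)-crotylboronic acid pinacol ester | C/C=C/CB1OC(C)(C)C(C)(C)O1 | starting material
3 | pinacol borate of alcohol 4 | CC1(C)OB(O[C@H](c2cc(OC)c(OC)c(OC)c2)[C@H](C=C)C)OC1(C)C | intermediate (not isolated)
4 | (1S,2S)-2-methyl-1-(3,4,5-trimethoxyphenyl)but-3-en-1-ol (anti) | O[C@H](c1cc(OC)c(OC)c(OC)c1)[C@H](C=C)C | intermediate
5 | bis(9-BBN) adduct of 4 (C-alkylborane, O-borinate) | C1CCC2CCCC1B2O[C@H](c1cc(OC)c(OC)c(OC)c1)[C@H](CCB1C2CCCC1CCC2)C | intermediate (not isolated)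
6 | (1S,2S)-2-methyl-1-(3,4,5-trimethoxyphenyl)butane-1,4-diol | O[C@H](c1cc(OC)c(OC)c(OC)c1)[C@H](CCO)C | intermediate
7 | (4S,5S)-4-methyl-5-(3,4,5-trimethoxyphenyl)oxolan-2-one (4,5-trans) | O=C1O[C@H](c2cc(OC)c(OC)c(OC)c2)[C@@H](C)C1 | intermediate
8 | allyl bromide | C=CCBr | starting material
9 | (3S,4S,5S)-3-allyl-4-methyl-5-(3,4,5-trimethoxyphenyl)oxolan-2-one (3,4-trans) | O=C1O[C@H](c2cc(OC)c(OC)c(OC)c2)[C@@H](C)[C@@H]1CC=C | intermediate
10 | (3R,4S,5S)-3-allyl-4-methyl-5-(3,4,5-trimethoxyphenyl)oxolan-2-one (3,4-cis, 4,5-trans) | O=C1O[C@H](c2cc(OC)c(OC)c(OC)c2)[C@@H](C)[C@H]1CC=C | intermediate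
11 | diisobutylaluminium hemiacetal of 10 | CC(C)C[Al](CC(C)C)OC1O[C@H](c2cc(OC)c(OC)c(OC)c2)[C@@H](C)[C@H]1CC=C | intermediate (not isolated)
12 | (3R,4S,5S)-3-allyl-4-methyl-5-(3,4,5-trimethoxyphenyl)oxolan-2-yl acetate (anomers) | CC(=O)OC1O[C@H](c2cc(OC)c(OC)c(OC)c2)[C@@H](C)[C@H]1CC=C | intermediate
13 | methyl methoxyacetate | COCC(=O)OC | starting material
14 | 1,2-dimethoxy-1-(trimethylsilyloxy)ethene (E/Z) | COC=C(OC)O[Si](C)(C)C | intermediate
15 | methyl 2-[(2R,3R,4S,5S)-3-allyl-4-methyl-5-(3,4,5-trimethoxyphenyl)oxolan-2-yl]-2-methoxyacetate (C7 epimers) | COC(=O)C(OC)[C@@H]1O[C@H](c2cc(OC)c(OC)c(OC)c2)[C@@H](C)[C@H]1CC=C | intermediate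
16 | methyl 2-[(2R,3R,4S,5S)-3-(2,3-dihydroxypropyl)-4-methyl-5-(3,4,5-trimethoxyphenyl)oxolan-2-yl]-2-methoxyacetate | COC(=O)C(OC)[C@@H]1O[C@H](c2cc(OC)c(OC)c(OC)c2)[C@@H](C)[C@H]1CC(O)CO | intermediate (not isolated)
17 | methyl 2-methoxy-2-[(2R,3R,4S,5S)-4-methyl-3-(2-oxoethyl)-5-(3,4,5-trimethoxyphenyl)oxolan-2-yl]acetate | COC(=O)C(OC)[C@@H]1O[C@H](c2cc(OC)c(OC)c(OC)c2)[C@@H](C)[C@H]1CC=O | intermediate
18 | methyl 2-[(2R,3R,4S,5S)-3-(2-hydroxypent-4-en-1-yl)-4-methyl-5-(3,4,5-trimethoxyphenyl)oxolan-2-yl]-2-methoxyacetate | COC(=O)C(OC)[C@@H]1O[C@H](c2cc(OC)c(OC)c(OC)c2)[C@@H](C)[C@H]1CC(O)CC=C | intermediate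
19 | 1-[(2R,3R,4S,5S)-2-(2-hydroxy-1-methoxyethyl)-4-methyl-5-(3,4,5-trimethoxyphenyl)oxolan-3-yl]pent-4-en-2-ol | OCC(OC)[C@@H]1O[C@H](c2cc(OC)c(OC)c(OC)c2)[C@@H](C)[C@H]1CC(O)CC=C | intermediate
20 | 2-methoxy-2-[(2R,3R,4S,5S)-4-methyl-3-(2-oxopent-4-en-1-yl)-5-(3,4,5-trimethoxyphenyl)oxolan-2-yl]acetaldehyde (key-step precursor) | O=CC(OC)[C@@H]1O[C@H](c2cc(OC)c(OC)c(OC)c2)[C@@H](C)[C@H]1CC(=O)CC=C | intermediate
21 | (2S,3S,3aR,5R,7aR)-5-allyl-5-hydroxy-7-methoxy-3-methyl-2-(3,4,5-trimethoxyphenyl)-3,3a,4,5,7,7a-hexahydro-1-benzofuran-6(2H)-one (key-step product; trans-fused) | C=CC[C@@]1(O)C[C@H]2[C@H](C(OC)C1=O)O[C@H](c1cc(OC)c(OC)c(OC)c1)[C@H]2C | intermediate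
22 | (2S,3S,3aR,5R,7aR)-5-allyl-5,7-dimethoxy-3-methyl-2-(3,4,5-trimethoxyphenyl)-3,3a,4,5,7,7a-hexahydro-1-benzofuran-6(2H)-one | C=CC[C@@]1(OC)C[C@H]2[C@H](C(OC)C1=O)O[C@H](c1cc(OC)c(OC)c(OC)c1)[C@H]2C | intermediate
23 | 6-trimethylsilyl enol ether of 22 (C6=C7) | C=CC[C@@]1(OC)C[C@H]2[C@H](C(OC)=C1O[Si](C)(C)C)O[C@H](c1cc(OC)c(OC)c(OC)c1)[C@H]2C | intermediate (not isolated)
24 | (2S,3S,3aR,5R)-5-allyl-5,7-dimethoxy-3-methyl-2-(3,4,5-trimethoxyphenyl)-3,3a,4,5-tetrahydro-1-benzofuran-6(2H)-one | C=CC[C@@]1(OC)C[C@H]2C(=C(OC)C1=O)O[C@H](c1cc(OC)c(OC)c(OC)c1)[C@H]2C | intermediate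
25 | 6-trimethylsilyloxy dienol ether of 24 (C6=C7, C7a=C3a) | C=CC[C@@]1(OC)CC2=C(C(OC)=C1O[Si](C)(C)C)O[C@H](c1cc(OC)c(OC)c(OC)c1)[C@H]2C | intermediate (not isolated)
26 | (2S,3S,5R)-5-allyl-5,7-dimethoxy-3-methyl-2-(3,4,5-trimethoxyphenyl)-3,5-dihydro-1-benzofuran-6(2H)-one | C=CC[C@@]1(OC)C=C2C(=C(OC)C1=O)O[C@H](c1cc(OC)c(OC)c(OC)c1)[C@H]2C | target

## Step count and risks

Total step count: 16. Longest linear sequence: 15 (steps 1–6 and 8–16; step 7 is a one-step side branch).

Steps most likely to fail: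

1. Step 13 (key step). The facial selectivity at the C5 ketone may be poor if the substrate and catalyst preferences are not aligned, and aldol closure or β-alkoxide elimination may outrun carbene addition. Fallback: from 20, a samarium diiodide pinacol cyclisation (SmI2, t-BuOH, THF, −78 °C) would join C5 and C6 by ketyl addition under non-basic conditions and give the 5-allyl-7-methoxy-5,6-diol F1. Its C5 epimers would be separated, and Dess–Martin oxidation of the secondary C6 hydroxyl returns to the route at 21.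

2. Step 16. Hydride may be lost from the C3 methine instead of C4, which would lead on to aromatisation of the five-membered ring to a furan, and the electron-rich benzylic ether position may also be oxidised. Fallback: from 24, through the same dienol ether 25, N-bromosuccinimide (THF, −78 °C) should brominate C3a on the face anti to the C3 methyl group and give the 3a-bromo enone F2. In F2 the C3 hydrogen is syn to bromine, so only a C4 hydrogen is antiperiplanar; DBU (toluene, 0 °C → rt) then removes HBr by E2 and arrives at 26.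

3. Step 5. The facial selectivity of the protonation may be poor, or the product may re-equilibrate to the more stable trans lactone. Fallback: from 9, the enolate (LDA, −78 °C) is quenched with PhSeBr to give the 3-allyl-3-(phenylselanyl) lactone F3, with selenium anti to the methyl group. Radical deselenation (Bu3SnH, AIBN, benzene, 80 °C) then delivers hydrogen from the bulky stannane to the lactone radical anti to the methyl group and comes back to the route at 10.

Further compounds
F1 | step 13 | (2S,3S,3aR,5R,7aR)-5-allyl-7-methoxy-3-methyl-2-(3,4,5-trimethoxyphenyl)octahydro-1-benzofuran-5,6-diol (C6 and C7 epimers) | C=CC[C@@]1(O)C[C@H]2[C@H](C(OC)C1O)O[C@H](c1cc(OC)c(OC)c(OC)c1)[C@H]2C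
F2 | step 16 | 5-allyl-3a-bromo-5,7-dimethoxy-3-methyl-2-(3,4,5-trimethoxyphenyl)-3,3a,4,5-tetrahydro-1-benzofuran-6(2H)-one (Br anti to the C3 methyl) | C=CC[C@@]1(OC)C[C@@]2(Br)C(=C(OC)C1=O)O[C@H](c1cc(OC)c(OC)c(OC)c1)[C@H]2C
F3 | step 5 | 3-allyl-4-methyl-3-(phenylselanyl)-5-(3,4,5-trimethoxyphenyl)oxolan-2-one (Se anti to the C4 methyl) | O=C1O[C@H](c2cc(OC)c(OC)c(OC)c2)[C@@H](C)[C@]1(CC=C)[Se]c1ccccc1
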